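**Remark on numbering.** Abietane locants are used for skeletal atoms: C10 is the quaternary carbon (methyl C20, chain C1–C3), C5 carries the isopropenyl group (C4), C6 is the ring methylene, C7 the ketone, C8 and C9 the ring-fusion carbons, and C11–C14 the other arene carbons.

## Analysis of the target

The target is a 3,4-seco-abietane. It is a 1-tetralone in which ring B (C5, C6, C7, C8, C9, C10, with C7 the ketone) is fused through C8–C9 to the fully substituted benzene ring C. Ring A survives only as a propanoic acid chain on C10 and an isopropenyl group on C5.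

There are two adjacent stereocentres, the tertiary C5 and the quaternary benzylic C10. The isopropenyl group is cis to the acid chain and trans to the C10 methyl, which corresponds to (5S,10R).

Ring C carries, in order, C9, C11–OH, C12–OH, C13–isopropyl, C14–OH and C8. It is a hydroxyhydroquinone that oxidises in air to the hydroxyquinone, and its C14 hydroxyl is chelated to the C7 ketone.

The isopropenyl group does not tolerate strong protic or Lewis acids, which rules out a late cleavage of aryl methyl ethers. C5 is β, not α, to the ketone, so it cannot epimerise by enolisation.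

The difficulty lies in the crowded, regiodefined hexasubstituted arene beside a quaternary carbon, together with the vicinal tertiary/quaternary pair.

The strategy rests on one feature of ring C: the C14 and C12 oxygens are meta, with the isopropyl group on C13 between them, and C8=C9 is shared with ring B. This is the pattern produced when a vinylketene (carbonyl carbon becoming C14) combines with a siloxyalkyne (supplying C12–O and C13–isopropyl). The remaining C11 oxygen sits para to C14–OH and can be added afterwards through a quinone.

## Retrosynthetic reasoning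

**30 to 29.** The last operation is a redox adjustment only. The air-sensitive triol 30 is written as the reduction product of hydroxyquinone acid 29, so the sensitive oxidation level appears only in the final flask.

**29 to 28.** The C3 carboxyl is traced to the primary alcohol of 28. Carrying C3 as a protected alcohol keeps an acidic, enolisable carboxyl derivative out of all the enolate chemistry used earlier.

**28 to 26 (through 27).** Two changes are undone here: the C11–O bond and the C7 ketone. C11 is the only unsubstituted arene carbon, para to the C14 oxygen and ortho to the C12 oxygen, so a phenol-to-quinone oxidation of resorcinol 26 can only place oxygen there. The ketone is kept masked as the ethyl enol ether of 27 during this oxidation, because the arene is then electron-rich and unchelated; hydrolysis follows in the same flask.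

**26 to 25.** Both silyl groups are removed together: the aryl silyl ether at C12, which comes from the alkyne, and the silyl ether at C3.

**25 to 16 + 20.** This is the central disconnection. Four bonds of ring C are cut at once: C9–C11, C11–C12, C13–C14 and C14–C8. The arene is reduced to a dienyl diazomethyl ketone 16, which contains ring B with both stereocentres, and siloxyalkyne 20. Cutting here means that no substituent ever has to be introduced onto a preformed crowded arene; the order of substituents follows from connectivity. The forward reaction must generate a vinylketene from 16 and have it add 20 with the right orientation.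

**20 to 17.** The siloxyalkyne is the O-silylated ynolate obtained by one-carbon homologation of ester 17.

**16 to 14 to 13 to 12.** The diazo carbon (future C11) is put onto methyl ketone 14 by diazo transfer. The C9–acyl bond of 14 is cut back to dienyl triflate 13 by a carbonylative methyl coupling. The triflate comes from vinylogous ester 12 by enolisation towards C6, which creates the C6=C7 enol ether and the C8=C9 alkene in one operation.

**12 to 11 to 10 to 9.** The C7 oxygen is removed: the enol ether goes back to 1,3-dione 11, this to epoxy ketone 10, and this to enone 9. The oxygen is introduced only after C10 is quaternary. If it were introduced earlier, the ring would pass through a 1,3-dione with a mirror plane through C5 and C8, and the C5 stereocentre would be lost.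

**9 to 8 to 5 + 7.** The C10–C20 and C10–C1 bonds are cut as two successive α′-alkylations of enone 5. The enone double bond blocks enolisation towards C8. The methyl group is introduced second so that it enters trans to the isopropenyl group; this leaves the chain from iodide 7 cis, as required.

**5 to 3 to 1 + 2.** Enone 5 is the dehydrogenation product of ketone 3. The C4–C5 bond of 3 is cut by a catalytic asymmetric conjugate addition of the isopropenyl unit of 2 to cyclohexenone 1. This sets C5, the stereocentre from which C10 is later derived.

**7 to 6.** The iodide is the silyl ether of iodo alcohol 6.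

## Alternatives that were turned down

**Alternative 1:** The C4–C5 bond is disconnected inside a temporary ring A. In the forward direction, the enolate of the isopropyl ketone in the C10 side chain of enone A2 adds in Michael fashion to C5 of the C5=C6–C7=O unit. This closes a six-membered ring and gives the cis-fused tricyclic 3,7-diketone A1. Ring A then has to be opened again between C3 and C4, by Baeyer–Villiger oxidation and elimination, to reveal the isopropenyl group and the acid.

- For it: the cis ring fusion enforces exactly the cis relation between C4 and C1 that the target needs, so C5 follows from C10 by ring geometry. On this point it is stronger than the chosen route, which relies on facial selectivity in an enolate methylation.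
- Against it: the whole hexasubstituted arene must be made beforehand as its tris(methyl ether). The synthesis would then end with cleavage of three aryl methyl ethers by a strong Lewis acid in the presence of the isopropenyl group and the acid, which invites hydration, lactonisation or double-bond shift.
- Against it: the Baeyer–Villiger step must distinguish the C3 ketone from the C7 ketone on a very electron-rich aryl group.
- Against it: the Michael step joins a fully substituted enolate carbon to a carbon flanked by quaternary C10, so it is congested and reversible, and C10 still has to be made enantioselectively.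
- Comparison: the chosen strategy gives up ring-enforced relative configuration. In exchange, C5 is set by a catalyst on cyclohexenone, only silyl protection is used, and the arene is formed last.

**Alternative 2:** The C5–C6 bond is disconnected. In the forward direction, keto imide A4 is doubly deprotonated and the dienolate is oxidised by a divalent copper or trivalent iron salt. This couples C5 to C6, closes ring B and gives tetralone A3, with C5 set by the oxazolidinone.

- For it: the route is convergent, ring B and C5 arise in one step under auxiliary control, and the C11 oxygen is already present, so no late quinone chemistry is needed. On these two points it is as strong as or stronger than the chosen route.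
- Against it: C5 is a neopentyl-type enolate carbon next to quaternary C10, so the coupling is hindered.
- Against it: the methyl ester offers a third enolisable site, and the auxiliary must override the adjacent quaternary centre, which itself has to be made enantiopure on an aryl-substituted carbon.
- Against it: the C5 acyl group must afterwards be turned into isopropenyl through a methyl ketone, with C5 now α to a carbonyl and epimerisable, and with a 1,4-dicarbonyl prone to cyclodehydration.
- Against it: three methyl ethers again have to be cleaved.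
- Comparison: the chosen route keeps C5 non-epimerisable throughout and needs no conversion of an acyl group into the alkene. It pays with a two-step oxidation to reach the C11 oxygen.

**Alternative 3:** The C9–C10 bond is disconnected. In the forward direction, zerovalent palladium inserts into the aryl iodide of A6. The (E)-trisubstituted C10=C1 alkene then inserts in a 6-exo Heck cyclisation that forms C9–C10 and the quaternary centre, and β-hydride elimination re-forms the alkene at C1=C2, giving A5.

- For it: the aryl–quaternary carbon bond is made by a reaction type with a strong record for such centres, and C5 is adjacent and can direct the face. The route is convergent, and on convergence it is stronger than the largely linear chosen route.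
- Against it: the iodide lies between a methoxy group and the acyl-bearing C8 in a hexasubstituted ring, so oxidative addition and insertion are crowded.
- Against it: the configuration at C10 depends on alkene geometry and on one insertion geometry controlled only by C5.
- Against it: after the key step the C1=C2 alkene has to be reduced while the isopropenyl group is still masked as a tertiary silyl ether. That ether must later be eliminated towards the terminal alkene and not the tetrasubstituted one, and three methyl ethers must be cleaved.
- Comparison: the chosen route never has to form C9–C10, because it is a ring bond of the starting enone. It introduces the isopropenyl group as such in the first step and avoids ether cleavage.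

Key step: step 13

**Remark on step 1.** The sense of induction is assigned by analogy with aryl and alkenyl transfer under the same catalyst; should it prove opposite, the (S)-ligand would be used.

## Steps

Step 1
Reactants: 1 cyclohex-2-en-1-one; 2 4,4,5,5-tetramethyl-2-(prop-1-en-2-yl)-1,3,2-dioxaborolane
Product: 3 (R)-3-(prop-1-en-2-yl)cyclohexan-1-one
Conditions: [RhCl(C2H4)2]2 (1.5 mol %), (R)-BINAP (3.3 mol %), aq. KOH, dioxane/H2O 10:1, 40 °C
Reagents that add atoms: none
Why: Hayashi–Miyaura asymmetric 1,4-addition; the alkenyl group is transferred from boron to monovalent rhodium and the BINAP complex carbometalates one enantioface of the enone, which sets C5; protonation of the rhodium enolate by water releases the ketone.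

Step 2
Reactants: 3 (R)-3-(prop-1-en-2-yl)cyclohexan-1-one
Product: 5 (R)-5-(prop-1-en-2-yl)cyclohex-2-en-1-one, via trimethylsilyl enol ether 4 (not isolated)
Conditions: LiTMP (lithium 2,2,6,6-tetramethylpiperidide), TMSCl, THF, −78 °C (in situ quench); then Pd(OAc)2 (1.05 equiv), MeCN, rt
Reagents that add atoms: none
Why: Saegusa–Ito oxidation; the bulky amide should take the kinetic proton from the unhindered C8 methylene and not from C10 beside the substituted C5, and divalent palladium then converts the enol silane into the C7=C8 enone; a regioisomeric by-product would be removed by chromatography.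

Step 3
Reactants: 6 3-iodopropan-1-ol
Product: 7 tert-butyl(3-iodopropoxy)diphenylsilane
Conditions: TBDPSCl, imidazole, CH2Cl2, 0 °C to rt
Reagents that add atoms: tert-butyl(chloro)diphenylsilane, CC(C)(C)[Si](Cl)(c1ccccc1)c1ccccc1
Why: Silylation of a primary alcohol; the diphenyl silyl ether is chosen over the dimethyl analogue because it must survive the acid-catalysed enol ether formation of step 8 and is cleaved by fluoride in step 14.

Step 4
Reactants: 5 (R)-5-(prop-1-en-2-yl)cyclohex-2-en-1-one; 7 tert-butyl(3-iodopropoxy)diphenylsilane
Product: 8 (5R,6S)-6-{3-[(tert-butyldiphenylsilyl)oxy]propyl}-5-(prop-1-en-2-yl)cyclohex-2-en-1-one (chain trans to isopropenyl)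
Conditions: LiN(iPr)2, THF, −78 °C; then 7, DMPU, −78 to −30 °C
Reagents that add atoms: none
Why: Kinetic α′-deprotonation of the enone gives the cross-conjugated lithium dienolate, which is alkylated at C10 by the primary iodide; the C7=C8 double bond prevents enolisation on the other side, and the configuration formed at C10 is erased in step 5.

Step 5
Reactants: 8 (5R,6S)-6-{3-[(tert-butyldiphenylsilyl)oxy]propyl}-5-(prop-1-en-2-yl)cyclohex-2-en-1-one
Product: 9 (5S,6R)-6-{3-[(tert-butyldiphenylsilyl)oxy]propyl}-6-methyl-5-(prop-1-en-2-yl)cyclohex-2-en-1-one (methyl trans to isopropenyl; chain cis)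
Conditions: LiN(iPr)2, THF, −78 °C; then MeI, DMPU, −78 to −40 °C
Reagents that add atoms: iodomethane, CI
Why: Second α′-alkylation, which creates the quaternary C10 under substrate control by C5: in the dienolate the isopropenyl group should stand pseudoaxial to avoid allylic strain with the C10 chain, so iodomethane should enter on the opposite face, giving methyl trans and chain cis to isopropenyl.

Step 6
Reactants: 9 (5S,6R)-6-{3-[(tert-butyldiphenylsilyl)oxy]propyl}-6-methyl-5-(prop-1-en-2-yl)cyclohex-2-en-1-one
Product: 10 3-{3-[(tert-butyldiphenylsilyl)oxy]propyl}-3-methyl-4-(prop-1-en-2-yl)-7-oxabicyclo[4.1.0]heptan-2-one (C7–C8 epoxide expected anti to isopropenyl; C5 and C10 as in 9)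
Conditions: 30% H2O2, NaOH (cat.), MeOH, 0 °C
Reagents that add atoms: hydrogen peroxide, OO
Why: Weitz–Scheffer nucleophilic epoxidation; hydroperoxide adds only to the electron-poor enone at C7 and leaves the isopropenyl group alone, and the epoxide configuration is of no consequence because C7 and C8 become sp2 again in steps 7 and 8.

Step 7
Reactants: 10 the epoxy ketone of step 6
Product: 11 4-{3-[(tert-butyldiphenylsilyl)oxy]propyl}-4-methyl-5-(prop-1-en-2-yl)cyclohexane-1,3-dione (C5 and C10 as in 9)
Conditions: Pd(PPh3)4 (5 mol %), dppe (5 mol %), toluene, 100 °C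
Reagents that add atoms: none
Why: Isomerisation of an α,β-epoxy ketone to a β-diketone catalysed by zerovalent palladium (oxidative addition at the C8–O bond, β-hydride elimination from C7, tautomerisation); because C10 is already quaternary the dione has no mirror plane and C5 stays stereogenic.

Step 8
Reactants: 11 the 1,3-dione of step 7
Product: 12 6-{3-[(tert-butyldiphenylsilyl)oxy]propyl}-3-ethoxy-6-methyl-5-(prop-1-en-2-yl)cyclohex-2-en-1-one (C9 ketone and C7 ethoxy; C5 and C10 as in 9)
Conditions: EtOH, PPTS (10 mol %), benzene, reflux with azeotropic removal of water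
Reagents that add atoms: ethanol, CCO
Why: Acid-catalysed enol ether formation under equilibrating conditions; ethanol attacks the unhindered C7 carbonyl while the C9 carbonyl beside the quaternary centre is retained, giving the less strained vinylogous ester, and the mild acid leaves the diphenyl silyl ether and the isopropenyl group intact.

Step 9
Reactants: 12 the vinylogous ester of step 8
Product: 13 6-{3-[(tert-butyldiphenylsilyl)oxy]propyl}-3-ethoxy-6-methyl-5-(prop-1-en-2-yl)cyclohexa-1,3-dien-1-yl trifluoromethanesulfonate (C5 and C10 as in 9)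
Conditions: KN(SiMe3)2, THF, −78 °C; then PhNTf2, −78 to 0 °C
Reagents that add atoms: N-phenylbis(trifluoromethanesulfonimide), O=S(=O)(N(c1ccccc1)S(=O)(=O)C(F)(F)F)C(F)(F)F
Why: With no hydrogen left on C10 the base removes a γ-hydrogen from C6 and forms the extended dienolate, which is sulfonylated on the C9 oxygen (enol triflate formation); this creates the C6=C7 enol ether and the C8=C9 alkene together.

Step 10
Reactants: 13 the dienyl triflate of step 9
Product: 14 1-[6-{3-[(tert-butyldiphenylsilyl)oxy]propyl}-3-ethoxy-6-methyl-5-(prop-1-en-2-yl)cyclohexa-1,3-dien-1-yl]ethan-1-one (C5 and C10 as in 9)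
Conditions: Pd(PPh3)4 (5 mol %), LiCl, Me4Sn, CO (3 atm), THF, 60 °C
Reagents that add atoms: carbon monoxide, [C-]#[O+]; tetramethylstannane, C[Sn](C)(C)C
Why: Carbonylative Stille coupling: zerovalent palladium adds to the dienyl triflate, CO inserts, a methyl group is transferred from tin and reductive elimination gives the methyl ketone; the neutral conditions preserve the enol ether.

Step 11
Reactants: 14 the methyl ketone of step 10
Product: 16 2-diazo-1-[6-{3-[(tert-butyldiphenylsilyl)oxy]propyl}-3-ethoxy-6-methyl-5-(prop-1-en-2-yl)cyclohexa-1,3-dien-1-yl]ethan-1-one (C5 and C10 as in 9), via trifluoroacetyl diketone 15 (not isolated)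
Conditions: LiN(SiMe3)2, THF, −78 °C; CF3CO2CH2CF3; then MsN3, Et3N, H2O, MeCN, rt
Reagents that add atoms: methanesulfonyl azide, CS(=O)(=O)N=[N+]=[N-]
Why: Detrifluoroacetylative diazo transfer of the Regitz type: the kinetic enolate of the methyl group is trifluoroacetylated and the activated diketone accepts the diazo group from the sulfonyl azide with loss of the trifluoroacetyl group; deprotonation at −78 °C should take the methyl hydrogen and leave the vinylogous C5 hydrogen untouched.

Step 12
Reactants: 17 ethyl 2-methylpropanoate
Product: 20 triisopropyl[(3-methylbut-1-yn-1-yl)oxy]silane, via lithium dibromoenolate 18 (not isolated), via lithium ynolate 19 (not isolated)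
Conditions: CH2Br2, LiTMP, THF, −78 °C; LiN(SiMe3)2; n-BuLi, −78 °C to rt; then iPr3SiCl, −78 °C to rt
Reagents that add atoms: dibromomethane, BrCBr; chlorotri(propan-2-yl)silane, CC(C)[Si](Cl)(C(C)C)C(C)C
Why: Kowalski ester homologation stopped at the ynolate: LiCHBr2 adds to the ester, bromine–lithium exchange on the dibromo enolate triggers a 1,2-shift of the isopropyl group with loss of LiBr, and the bulky chlorosilane silylates the ynolate on oxygen.

Step 13
Reactants: 16 the dienyl diazomethyl ketone of step 11; 20 triisopropyl[(3-methylbut-1-yn-1-yl)oxy]silane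
Product: 25 5-{3-[(tert-butyldiphenylsilyl)oxy]propyl}-8-ethoxy-5-methyl-2-(propan-2-yl)-6-(prop-1-en-2-yl)-3-[(triisopropylsilyl)oxy]-5,6-dihydronaphthalen-1-ol (C14 phenol and C12 silyl ether and C11–H; C5 and C10 as in 9), via vinylketene 21 (not isolated), via vinylcyclobutenone 22 (not isolated), via dienylketene 23 (not isolated), via cyclohexadienone 24 (not isolated)
Conditions: 20 (2 equiv), hν (300 nm, borosilicate filter), degassed ClCH2CH2Cl, rt; then 80 °C
Reagents that add atoms: none
Why: Danheiser benzannulation in its photochemical form (unsaturated α-diazo ketone plus siloxyalkyne), a known reaction type applied here to a dienyl diazo ketone. Light expels N2 from 16 and the Wolff rearrangement shifts C9 onto the diazo carbon (bond C9–C11), giving vinylketene 21 whose carbonyl carbon is the future C14. The siloxyalkyne adds across the ketene C=C in a [2+2] cycloaddition (bonds C13–C14 and C11–C12) to give cyclobutenone 22, which opens by 4π electrocyclisation to dienylketene 23; ring C then closes by 6π electrocyclisation between C14 and C8, and dienone 24 tautomerises to the phenol. No stereocentre is created; C5 and C10 are remote from the reacting atoms and no acid or base is present, so they, the enol ether, the isopropenyl group and the silyl ethers should persist. The step needs regiocontrol in the cycloaddition and chemoselectivity for the alkyne: the oxygen-polarised alkyne attacks the ketene carbonyl carbon with its isopropyl-bearing carbon, which places isopropyl on C13 beside the C14 hydroxyl and the silyloxy group on C12, and the siloxyalkyne, used in excess, is by far the most nucleophilic π-bond present. A premature 6π closure of 21 onto C6 is excluded because C11 and C7 are trans across the ring C8=C9 bond. Heating after irradiation completes the conversion of any 22 that has accumulated.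

Step 14
Reactants: 25 the ring C phenol of step 13
Product: 26 8-ethoxy-5-(3-hydroxypropyl)-5-methyl-2-(propan-2-yl)-6-(prop-1-en-2-yl)-5,6-dihydronaphthalene-1,3-diol (C5 and C10 as in 9)
Conditions: Bu4NF, THF, 0 °C to rt; aq. NH4Cl work-up; argon
Reagents that add atoms: none
Why: Fluoride cleaves the aryl triisopropylsilyl ether and the primary diphenyl silyl ether; freeing the C12 phenol makes ring C an electron-rich, unchelated resorcinol for step 15 and removes the bulky silyl group beside C11, while the enol ether survives the near-neutral work-up.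

Step 15
Reactants: 26 the resorcinol of step 14
Product: 28 2-hydroxy-8-(3-hydroxypropyl)-8-methyl-3-(propan-2-yl)-7-(prop-1-en-2-yl)-7,8-dihydronaphthalene-1,4,5(6H)-trione (12-hydroxy-11,14-quinone with C7 ketone; C5 and C10 as in 9), via quinone enol ether 27 (not isolated)
Conditions: (KSO3)2NO, KH2PO4, acetone/H2O, rt; then 2 M HCl, rt
Reagents that add atoms: potassium nitrosodisulfonate, [K+].[K+].[O-]S(=O)(=O)N([O])S(=O)(=O)[O-]; water, O
Why: Teuber oxidation: the nitroxyl radical abstracts a phenolic hydrogen and a second equivalent couples at C11, the only free ring position (para to the C14 oxygen, ortho to the C12 oxygen), which gives the 2-hydroxy-1,4-benzoquinone; acidification then hydrolyses the enol ether to the C7 ketone. Oxidising before the ketone is unveiled avoids a chelated, acyl-deactivated phenol.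

Step 16
Reactants: 28 the hydroxyquinone alcohol of step 15
Product: 29 3-[7-hydroxy-1-methyl-4,5,8-trioxo-6-(propan-2-yl)-2-(prop-1-en-2-yl)-1,2,3,4,5,8-hexahydronaphthalen-1-yl]propanoic acid (C5 and C10 as in the target)
Conditions: TEMPO (20 mol %), PhI(OAc)2 (2.2 equiv), MeCN/H2O 1:1, rt
Reagents that add atoms: water, O
Why: Oxoammonium-catalysed oxidation of the primary alcohol to the aldehyde and, through its hydrate, to the acid; the quinone is already at a high oxidation level, its C13 position is blocked, and the isopropenyl group and ketone are inert to this oxidant.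

Step 17
Reactants: 29 the hydroxyquinone acid of step 16
Product: 30 3-[(1R,2S)-5,7,8-trihydroxy-1-methyl-4-oxo-6-(propan-2-yl)-2-(prop-1-en-2-yl)-1,2,3,4-tetrahydronaphthalen-1-yl]propanoic acid (target)
Conditions: Na2S2O4, EtOAc/H2O, rt, argon; acidic work-up under argon
Reagents that add atoms: none
Why: Dithionite reduces the quinone to the hydroquinone under near-neutral aqueous conditions and should not touch the aryl ketone, the alkene or the acid; it is done last and under argon because the triol reoxidises in air.

## Compound list

1 | cyclohex-2-en-1-one | O=C1C=CCCC1 | starting material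
2 | 4,4,5,5-tetramethyl-2-(prop-1-en-2-yl)-1,3,2-dioxaborolane | CC(=C)B1OC(C)(C)C(C)(C)O1 | starting material
3 | (R)-3-(prop-1-en-2-yl)cyclohexan-1-one | C=C(C)[C@@H]1CCCC(=O)C1 | intermediate
4 | (R)-trimethyl{[5-(prop-1-en-2-yl)cyclohex-1-en-1-yl]oxy}silane | C=C(C)[C@@H]1CCC=C(O[Si](C)(C)C)C1 | intermediate
5 | (R)-5-(prop-1-en-2-yl)cyclohex-2-en-1-one | C=C(C)[C@@H]1CC=CC(=O)C1 | intermediate
6 | 3-iodopropan-1-ol | OCCCI | starting material
7 | tert-butyl(3-iodopropoxy)diphenylsilane | CC(C)(C)[Si](c1ccccc1)(c1ccccc1)OCCCI | intermediate
8 | (5R,6S)-6-{3-[(tert-butyldiphenylsilyl)oxy]propyl}-5-(prop-1-en-2-yl)cyclohex-2-en-1-one | C=C(C)[C@@H]1CC=CC(=O)[C@H]1CCCO[Si](c2ccccc2)(c2ccccc2)C(C)(C)C | intermediate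
9 | (5S,6R)-6-{3-[(tert-butyldiphenylsilyl)oxy]propyl}-6-methyl-5-(prop-1-en-2-yl)cyclohex-2-en-1-one | C=C(C)[C@@H]1CC=CC(=O)[C@]1(C)CCCO[Si](c2ccccc2)(c2ccccc2)C(C)(C)C | intermediate
10 | 3-{3-[(tert-butyldiphenylsilyl)oxy]propyl}-3-methyl-4-(prop-1-en-2-yl)-7-oxabicyclo[4.1.0]heptan-2-one (epoxide anti to isopropenyl expected) | C=C(C)[C@@H]1C[C@H]2O[C@H]2C(=O)[C@]1(C)CCCO[Si](c3ccccc3)(c3ccccc3)C(C)(C)C | intermediate
11 | 4-{3-[(tert-butyldiphenylsilyl)oxy]propyl}-4-methyl-5-(prop-1-en-2-yl)cyclohexane-1,3-dione | C=C(C)[C@@H]1CC(=O)CC(=O)[C@]1(C)CCCO[Si](c2ccccc2)(c2ccccc2)C(C)(C)C | intermediate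
12 | 6-{3-[(tert-butyldiphenylsilyl)oxy]propyl}-3-ethoxy-6-methyl-5-(prop-1-en-2-yl)cyclohex-2-en-1-one | C=C(C)[C@@H]1CC(OCC)=CC(=O)[C@]1(C)CCCO[Si](c2ccccc2)(c2ccccc2)C(C)(C)C | intermediate
13 | 6-{3-[(tert-butyldiphenylsilyl)oxy]propyl}-3-ethoxy-6-methyl-5-(prop-1-en-2-yl)cyclohexa-1,3-dien-1-yl trifluoromethanesulfonate | C=C(C)[C@@H]1C=C(OCC)C=C(OS(=O)(=O)C(F)(F)F)[C@]1(C)CCCO[Si](c2ccccc2)(c2ccccc2)C(C)(C)C | intermediate
14 | 1-[6-{3-[(tert-butyldiphenylsilyl)oxy]propyl}-3-ethoxy-6-methyl-5-(prop-1-en-2-yl)cyclohexa-1,3-dien-1-yl]ethan-1-one | C=C(C)[C@@H]1C=C(OCC)C=C(C(C)=O)[C@]1(C)CCCO[Si](c2ccccc2)(c2ccccc2)C(C)(C)C | intermediate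
15 | 1-[6-{3-[(tert-butyldiphenylsilyl)oxy]propyl}-3-ethoxy-6-methyl-5-(prop-1-en-2-yl)cyclohexa-1,3-dien-1-yl]-4,4,4-trifluorobutane-1,3-dione | C=C(C)[C@@H]1C=C(OCC)C=C(C(=O)CC(=O)C(F)(F)F)[C@]1(C)CCCO[Si](c2ccccc2)(c2ccccc2)C(C)(C)C | intermediate
16 | 2-diazo-1-[6-{3-[(tert-butyldiphenylsilyl)oxy]propyl}-3-ethoxy-6-methyl-5-(prop-1-en-2-yl)cyclohexa-1,3-dien-1-yl]ethan-1-one | C=C(C)[C@@H]1C=C(OCC)C=C(C(=O)C=[N+]=[N-])[C@]1(C)CCCO[Si](c2ccccc2)(c2ccccc2)C(C)(C)C | intermediate
17 | ethyl 2-methylpropanoate | CCOC(=O)C(C)C | starting material
18 | lithium 1,1-dibromo-3-methylbut-1-en-2-olate | [Li+].[O-]C(=C(Br)Br)C(C)C | intermediate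
19 | lithium 3-methylbut-1-yn-1-olate | [Li+].[O-]C#CC(C)C | intermediate
20 | triisopropyl[(3-methylbut-1-yn-1-yl)oxy]silane | CC(C)C#CO[Si](C(C)C)(C(C)C)C(C)C | intermediate
21 | 2-[6-{3-[(tert-butyldiphenylsilyl)oxy]propyl}-3-ethoxy-6-methyl-5-(prop-1-en-2-yl)cyclohexa-1,3-dien-1-yl]ethen-1-one (vinylketene) | C=C(C)[C@@H]1C=C(OCC)C=C(C=C=O)[C@]1(C)CCCO[Si](c2ccccc2)(c2ccccc2)C(C)(C)C | intermediate
22 | 4-[6-{3-[(tert-butyldiphenylsilyl)oxy]propyl}-3-ethoxy-6-methyl-5-(prop-1-en-2-yl)cyclohexa-1,3-dien-1-yl]-2-(propan-2-yl)-3-[(triisopropylsilyl)oxy]cyclobut-2-en-1-one (C11 configuration undefined, lost on ring opening) | C=C(C)[C@@H]1C=C(OCC)C=C(C2C(O[Si](C(C)C)(C(C)C)C(C)C)=C(C(C)C)C2=O)[C@]1(C)CCCO[Si](c3ccccc3)(c3ccccc3)C(C)(C)C | intermediate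
23 | 4-[6-{3-[(tert-butyldiphenylsilyl)oxy]propyl}-3-ethoxy-6-methyl-5-(prop-1-en-2-yl)cyclohexa-1,3-dien-1-yl]-2-(propan-2-yl)-3-[(triisopropylsilyl)oxy]buta-1,3-dien-1-one (C9 cis to C13 across C11=C12) | C=C(C)[C@@H]1C=C(OCC)C=C(/C=C(/O[Si](C(C)C)(C(C)C)C(C)C)C(C(C)C)=C=O)[C@]1(C)CCCO[Si](c2ccccc2)(c2ccccc2)C(C)(C)C | intermediate
24 | 5-{3-[(tert-butyldiphenylsilyl)oxy]propyl}-8-ethoxy-5-methyl-2-(propan-2-yl)-6-(prop-1-en-2-yl)-3-[(triisopropylsilyl)oxy]-6,8a-dihydronaphthalen-1(5H)-one (C8 configuration undefined, lost on tautomerisation) | C=C(C)[C@@H]1C=C(OCC)C2C(=O)C(C(C)C)=C(O[Si](C(C)C)(C(C)C)C(C)C)C=C2[C@]1(C)CCCO[Si](c3ccccc3)(c3ccccc3)C(C)(C)C | intermediate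
25 | 5-{3-[(tert-butyldiphenylsilyl)oxy]propyl}-8-ethoxy-5-methyl-2-(propan-2-yl)-6-(prop-1-en-2-yl)-3-[(triisopropylsilyl)oxy]-5,6-dihydronaphthalen-1-ol | C=C(C)[C@@H]1C=C(OCC)c2c(O)c(C(C)C)c(O[Si](C(C)C)(C(C)C)C(C)C)cc2[C@]1(C)CCCO[Si](c3ccccc3)(c3ccccc3)C(C)(C)C | intermediate
26 | 8-ethoxy-5-(3-hydroxypropyl)-5-methyl-2-(propan-2-yl)-6-(prop-1-en-2-yl)-5,6-dihydronaphthalene-1,3-diol | C=C(C)[C@@H]1C=C(OCC)c2c(O)c(C(C)C)c(O)cc2[C@]1(C)CCCO | intermediate
27 | 5-ethoxy-2-hydroxy-8-(3-hydroxypropyl)-8-methyl-3-(propan-2-yl)-7-(prop-1-en-2-yl)-7,8-dihydronaphthalene-1,4-dione | C=C(C)[C@@H]1C=C(OCC)C2=C(C(=O)C(O)=C(C(C)C)C2=O)[C@]1(C)CCCO | intermediate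
28 | 2-hydroxy-8-(3-hydroxypropyl)-8-methyl-3-(propan-2-yl)-7-(prop-1-en-2-yl)-7,8-dihydronaphthalene-1,4,5(6H)-trione | C=C(C)[C@@H]1CC(=O)C2=C(C(=O)C(O)=C(C(C)C)C2=O)[C@]1(C)CCCO | intermediate
29 | 3-[7-hydroxy-1-methyl-4,5,8-trioxo-6-(propan-2-yl)-2-(prop-1-en-2-yl)-1,2,3,4,5,8-hexahydronaphthalen-1-yl]propanoic acid | C=C(C)[C@@H]1CC(=O)C2=C(C(=O)C(O)=C(C(C)C)C2=O)[C@]1(C)CCC(=O)O | intermediate
30 | 3-[(1R,2S)-5,7,8-trihydroxy-1-methyl-4-oxo-6-(propan-2-yl)-2-(prop-1-en-2-yl)-1,2,3,4-tetrahydronaphthalen-1-yl]propanoic acid | C=C(C)[C@@H]1CC(=O)c2c(O)c(C(C)C)c(O)c(O)c2[C@]1(C)CCC(=O)O | target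

## Step count and least certain steps

Total: 17 steps. Longest linear sequence: 15 steps (steps 1, 2, 4 to 11 and 13 to 17); steps 3 and 12 are side branches.

**Step 13 (key step).** The vinylketene may be consumed before it meets the alkyne: by cycloaddition with the electron-rich enol ether of a second molecule, by dimerisation, or by traces of water. The cycloaddition itself may be slow because C11 lies beside the crowded C9–C10 region. If the Wolff shift is not concerted, the acyl carbene could also add to the isopropenyl group.

Fallback, setting out from 13 and returning at 28: the triflate is converted with hexamethylditin, Pd(PPh3)4 and LiCl into the dienylstannane F1. Tin–lithium exchange with MeLi gives the dienyllithium, which is added at −78 °C to 3-isopropoxy-4-isopropylcyclobut-3-ene-1,2-dione F2 (prepared from diisopropyl squarate with isopropylmagnesium chloride and then aqueous HCl). Addition occurs at the carbonyl next to the alkoxy-bearing carbon and gives the 4-hydroxycyclobutenone F3. Heating in toluene opens the four-membered ring to a dienylketene that closes onto C8 (Moore-type ring expansion); the resulting hydroquinone is oxidised with Ag2O to the isopropoxyquinone F4, which already carries the C11 oxygen. Fluoride, aqueous acid and brief dilute aqueous NaOH (to hydrolyse the vinylogous ester) then lead to 28. Ring C is still closed by a 6π closure between C14 and C8, but the ketene comes from a cyclobutenone and no light is needed.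

**Step 2.** Enolisation may be poorly regioselective, because the C8 and C10 methylenes differ only by the remote C5 substituent; material would then be lost to the regioisomeric enone.

Fallback, from 3 to 5: thermodynamically controlled formylation with ethyl formate and NaH goes to the less hindered C8 and gives the hydroxymethylene ketone F5. Deformylative diazo transfer with MsN3 and Et3N gives the α-diazo ketone F6. Rh2(OAc)4 then induces a 1,2-hydride shift of the carbenoid, which places the double bond at C7=C8 and returns 5.

**Step 5.** Facial selectivity in the methylation of the flat cross-conjugated dienolate may be insufficient, since only the neighbouring C5 substituent differentiates the two faces.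

Fallback, from 1 to 9: iodination with I2 and pyridine gives 2-iodocyclohex-2-en-1-one F7. B-alkyl Suzuki–Miyaura coupling with the 9-BBN adduct of allyl tert-butyldiphenylsilyl ether (PdCl2(dppf), Cs2CO3) gives the 2-substituted enone F8. Copper-catalysed asymmetric conjugate addition of isopropenylmagnesium bromide (CuBr·SMe2 with a chiral ferrocenyl diphosphine), with trapping of the regiodefined enolate by iodomethane in DMPU, gives the saturated ketone F9. Here the methyl group enters trans to the isopropenyl group that has just been added, on a chair-like ring. Dehydrogenation with 2-iodoxybenzoic acid, possible only towards C8, returns 9.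

**Step 10.** Methyl transfer from tin to the hindered acylpalladium species beside the quaternary carbon may be slow, so that the triflate decomposes or is reduced.

Fallback, from 13 to 14: aminocarbonylation with Pd(OAc)2, dppp, CO, N,O-dimethylhydroxylamine hydrochloride and Et3N gives the N-methoxy-N-methylamide F10, and MeMgBr converts it into 14.

**Step 15.** The radical oxidation may be unselective: attack at the enol ether or at allylic positions, or further oxidation of the hydroxyquinone in the aqueous medium.

Fallback, from 26 to 28, using ionic two-electron chemistry: ortho-formylation of the C12 phenol at C11 with MgCl2, Et3N and paraformaldehyde gives the aldehyde F11. Dakin oxidation with H2O2 and NaOH gives the 11,12,14-triol F12. Aqueous HCl hydrolyses the enol ether and Ag2O oxidises the triol to 28.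

## Further compounds

F1 | step 13 | tert-butyl{3-[4-ethoxy-1-methyl-6-(prop-1-en-2-yl)-2-(trimethylstannyl)cyclohexa-2,4-dien-1-yl]propoxy}diphenylsilane | C=C(C)[C@@H]1C=C(OCC)C=C([Sn](C)(C)C)[C@]1(C)CCCO[Si](c2ccccc2)(c2ccccc2)C(C)(C)C
F2 | step 13 | 3-isopropoxy-4-isopropylcyclobut-3-ene-1,2-dione | CC(C)OC1=C(C(C)C)C(=O)C1=O
F3 | step 13 | 4-[6-{3-[(tert-butyldiphenylsilyl)oxy]propyl}-3-ethoxy-6-methyl-5-(prop-1-en-2-yl)cyclohexa-1,3-dien-1-yl]-4-hydroxy-3-isopropoxy-2-isopropylcyclobut-2-en-1-one | C=C(C)[C@@H]1C=C(OCC)C=C(C2(O)C(OC(C)C)=C(C(C)C)C2=O)[C@]1(C)CCCO[Si](c3ccccc3)(c3ccccc3)C(C)(C)C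
F4 | step 13 | 8-{3-[(tert-butyldiphenylsilyl)oxy]propyl}-5-ethoxy-2-isopropoxy-8-methyl-3-(propan-2-yl)-7-(prop-1-en-2-yl)-7,8-dihydronaphthalene-1,4-dione | C=C(C)[C@@H]1C=C(OCC)C2=C(C(=O)C(OC(C)C)=C(C(C)C)C2=O)[C@]1(C)CCCO[Si](c3ccccc3)(c3ccccc3)C(C)(C)C
F5 | step 2 | (R)-2-(hydroxymethylene)-5-(prop-1-en-2-yl)cyclohexan-1-one | C=C(C)[C@@H]1CCC(=CO)C(=O)C1
F6 | step 2 | (R)-2-diazo-5-(prop-1-en-2-yl)cyclohexan-1-one | C=C(C)[C@@H]1CCC(=[N+]=[N-])C(=O)C1
F7 | step 5 | 2-iodocyclohex-2-en-1-one | O=C1CCCC=C1I
F8 | step 5 | 2-{3-[(tert-butyldiphenylsilyl)oxy]propyl}cyclohex-2-en-1-one | O=C1CCCC=C1CCCO[Si](c2ccccc2)(c2ccccc2)C(C)(C)C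
F9 | step 5 | 2-{3-[(tert-butyldiphenylsilyl)oxy]propyl}-2-methyl-3-(prop-1-en-2-yl)cyclohexan-1-one (methyl trans to isopropenyl) | C=C(C)[C@@H]1CCCC(=O)[C@]1(C)CCCO[Si](c2ccccc2)(c2ccccc2)C(C)(C)C
F10 | step 10 | 6-{3-[(tert-butyldiphenylsilyl)oxy]propyl}-3-ethoxy-N-methoxy-N,6-dimethyl-5-(prop-1-en-2-yl)cyclohexa-1,3-diene-1-carboxamide | C=C(C)[C@@H]1C=C(OCC)C=C(C(=O)N(C)OC)[C@]1(C)CCCO[Si](c2ccccc2)(c2ccccc2)C(C)(C)C
F11 | step 15 | 5-ethoxy-2,4-dihydroxy-8-(3-hydroxypropyl)-8-methyl-3-(propan-2-yl)-7-(prop-1-en-2-yl)-7,8-dihydronaphthalene-1-carbaldehyde | C=C(C)[C@@H]1C=C(OCC)c2c(O)c(C(C)C)c(O)c(C=O)c2[C@]1(C)CCCO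
F12 | step 15 | 8-ethoxy-5-(3-hydroxypropyl)-5-methyl-2-(propan-2-yl)-6-(prop-1-en-2-yl)-5,6-dihydronaphthalene-1,3,4-triol | C=C(C)[C@@H]1C=C(OCC)c2c(O)c(C(C)C)c(O)c(O)c2[C@]1(C)CCCO
A1 | alternative 1 | cis-fused tricyclic 3,7-diketone with gem-dimethyl C4 and tris(methyl ether) arene | CC1(C)C(=O)CC[C@@]2(C)c3c(OC)c(OC)c(C(C)C)c(OC)c3C(=O)C[C@@H]12
A2 | alternative 1 | ring B enone with the 4-methyl-3-oxopentyl chain on C10 | CC(C)C(=O)CC[C@]1(C)C=CC(=O)c2c(OC)c(C(C)C)c(OC)c(OC)c12
A3 | alternative 2 | tetralone with the N-acyl oxazolidinone on C5 | O=C(N1[C@H](Cc2ccccc2)COC1=O)[C@@H]3CC(=O)c4c(OC)c(C(C)C)c(OC)c(OC)c4[C@]3(C)CCC(=O)OC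
A4 | alternative 2 | aryl methyl ketone with the imide and ester arms on C10 | CC(=O)c1c(OC)c(C(C)C)c(OC)c(OC)c1[C@](C)(CCC(=O)OC)CC(=O)N2[C@H](Cc3ccccc3)COC2=O
A5 | alternative 3 | tetralone with quaternary C10 bearing methyl and the (E)-alkenyl chain | CC(C)(O[Si](CC)(CC)CC)[C@@H]1CC(=O)c2c(OC)c(C(C)C)c(OC)c(OC)c2[C@]1(C)/C=C/CO[Si](C)(C)C(C)(C)C
A6 | alternative 3 | aryl iodide ketone with the (E)-trisubstituted C10=C1 alkene | CC(C)(O[Si](CC)(CC)CC)[C@H](CC(=O)c1c(OC)c(C(C)C)c(OC)c(OC)c1I)/C(C)=C/CCO[Si](C)(C)C(C)(C)C
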